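**Retrosynthetic overview**
1. The target is read as epicatechin-(4β→8)-epicatechin-(4β→O→4)-[(2S,3S)-2,3-cis-3,4-cis-flavan-3,4-diol]. The last operations on the protected trimer 23 are deacetylation, desilylation and hydrogenolysis of twelve benzyl ethers and two aryl bromides.
2. The C4–O–C4 ether (step 17) comes from thiophilic ionisation of the middle-unit C4–S bond of dimer 15 and capture by the 3,4-cis 4-ol 22, made from (+)-epicatechin by C4 oxidation and ketone reduction.
3. The C4–C8 interflavan bond (step 10) comes from hard Lewis-acid ionisation of the C4–OMe group of top unit 9 in the presence of the C4–S group of 14, made from (−)-epicatechin.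
4. Top unit 9 (step 5) has ring C built de novo by a three-component oxa-[4+2] cycloaddition: aldehyde 6 and HC(OMe)3 give a methoxy ortho-quinone methide, which adds (Z)-enol acetate 3, forming C3–C4 and closing ring C through O1–C2. The enabling feature is that O1 is a phenolic oxygen on C8a of ring A, ortho to C4a which carries benzylic C4. O1–C8a–C4a–C4 is therefore a latent ortho-quinone methide heterodiene and C2–C3 a cis β-acyloxystyrene; the C4 methoxy group of the adduct is the leaving group for line 3.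
5. Ring order: all rings of the middle and bottom units come intact from the two epicatechins; ring C of the top unit is the only ring formed (step 5).

Key step: step 5

Assumption: (+)-epicatechin (2S,3S) is taken as a purchasable starting material, like (−)-epicatechin.
Assumption: C4 of 9 is drawn as the 3,4-trans epimer expected under the equilibrating acid conditions; its C4 epimer would ionise to the same cation in step 10.
Assumption: the acid for step 5 is defined as the enantiomer that gives the (2R,3R) adduct 9.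

**Step 1**
Reactants: 1 3,4-bis(benzyloxy)benzaldehyde
Product: 2 4-ethynyl-1,2-bis(benzyloxy)benzene
Conditions: dimethyl (1-diazo-2-oxopropyl)phosphonate, K2CO3, MeOH, 0 °C → rt
Reagents that add atoms: dimethyl (1-diazo-2-oxopropyl)phosphonate, COP(=O)(OC)C(=[N+]=[N-])C(C)=O
Why: Ohira–Bestmann (Seyferth–Gilbert) homologation turns the electron-rich aryl aldehyde into the terminal alkyne under carbonate conditions that leave benzyl ethers untouched.

**Step 2**
Reactants: 2 4-ethynyl-1,2-bis(benzyloxy)benzene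
Product: 3 (Z)-2-[3,4-bis(benzyloxy)phenyl]ethenyl acetate
Conditions: AcOH, Ru(η3-CH2C(CH3)CH2)2(Ph2P(CH2)4PPh2) (cat.), toluene, 45 °C
Reagents that add atoms: acetic acid, CC(=O)O
Why: Ruthenium-catalysed anti-Markovnikov addition of a carboxylic acid to a terminal arylalkyne is known to give the (Z)-alk-1-enyl ester, so the cis alkene geometry that becomes the 2,3-cis relationship is fixed here.

**Step 3**
Reactants: 4 2,4,6-trihydroxybenzaldehyde
Product: 5 2,4-bis(benzyloxy)-6-hydroxybenzaldehyde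
Conditions: BnBr (2 equiv), K2CO3, DMF, 0 °C → rt
Reagents that add atoms: benzyl bromide, BrCc1ccccc1
Why: Williamson etherification in which the hydroxyl that is hydrogen-bonded to the formyl group is the least reactive, so two equivalents of halide leave exactly that phenol free.

**Step 4**
Reactants: 5 2,4-bis(benzyloxy)-6-hydroxybenzaldehyde
Product: 6 4,6-bis(benzyloxy)-3-bromo-2-hydroxybenzaldehyde
Conditions: NBS (1 equiv), CH2Cl2, −20 °C
Reagents that add atoms: N-bromosuccinimide, O=C1CCC(=O)N1Br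
Why: Electrophilic aromatic bromination is expected ortho to the chelated phenol, as in the halogenation of 2-hydroxy-4,6-dialkoxyacetophenones, and places the blocking bromine on the future C8.

**Step 5**
Reactants: 6 4,6-bis(benzyloxy)-3-bromo-2-hydroxybenzaldehyde; 3 (Z)-2-[3,4-bis(benzyloxy)phenyl]ethenyl acetate
Product: 9 3-O-acetyl-5,7,3',4'-tetra-O-benzyl-8-bromo-4β-methoxy-(−)-epicatechin [(2R,3R,4S)-chroman-3-yl acetate], via dimethyl acetal 7 (not isolated), via methoxy ortho-quinone methide 8 (not isolated)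
Conditions: HC(OMe)3, [3,3'-bis(2,4,6-triisopropylphenyl)-1,1'-binaphthalene-2,2'-diyl] N-triflylphosphoramide (cat.) as the single enantiomer giving 9, 5 Å MS, CH2Cl2, 0 °C; then 3 (excess), −20 °C → rt
Reagents that add atoms: trimethyl orthoformate, COC(OC)OC
Why: Proposed new method: the chiral acid converts 6 with trimethyl orthoformate into acetal 7 and ionises it to the methoxy ortho-quinone methide 8 (as its O-protonated oxocarbenium form, ion-paired and hydrogen-bonded through the phenolic OH to the chiral anion), which reacts as the heterodiene O=C8a–C4a=C4 with the (Z)-enol acetate 3 in an asynchronous inverse-electron-demand oxa-[4+2] cycloaddition in which C3–C4 forms first and the phenolic oxygen then forms O1–C2 at the benzylic carbon. The closest known reactions are the acid-catalysed three-component chroman synthesis from salicylaldehydes, trimethyl orthoformate and styrenes and the chiral phosphoric or N-triflylphosphoramide acid-catalysed [4+2] cycloadditions of ortho-quinone methides with styrenes; an aryl enol ester as the 2π partner and the enantioselective three-component version are the untested elements. Ring C is the only ring closed, by [4+2] cycloaddition, formally a 6-endo capture of the C2 benzylic cation by O1. C2 and C3 arise cis because the addition is suprafacial on the (Z)-alkene, their absolute (2R,3R) sense is to come from the chiral counter-anion that differentiates the two alkene faces in the ion-paired transition state, and C4 is expected 3,4-trans after acid equilibration but is erased in step 10. The step needs regioselectivity, which the strongly donating 3,4-bis(benzyloxy)phenyl group should secure over the weakly donating acetoxy group by making the acetoxy-bearing carbon the nucleophilic terminus and the benzylic carbon the cationic one, and chemoselectivity over Friedel–Crafts self-condensation, which the C8 bromine and the doubly flanked C6–H of ring A should secure.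

**Step 6**
Reactants: 10 (−)-epicatechin
Product: 11 5,7,3',4'-tetra-O-benzyl-(−)-epicatechin
Conditions: BnBr, K2CO3, DMF, 0 °C → rt
Reagents that add atoms: benzyl bromide, BrCc1ccccc1
Why: Williamson etherification with carbonate alkylates only the four phenols and leaves the secondary 3-OH and both stereocentres untouched.

**Step 7**
Reactants: 11 5,7,3',4'-tetra-O-benzyl-(−)-epicatechin
Product: 12 5,7,3',4'-tetra-O-benzyl-3-O-(tert-butyldimethylsilyl)-(−)-epicatechin
Conditions: TBSOTf, 2,6-lutidine, CH2Cl2, 0 °C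
Reagents that add atoms: tert-butyldimethylsilyl triflate, CC(C)(C)[Si](C)(C)OS(=O)(=O)C(F)(F)F
Why: Silylation of the hindered axial 3-OH with the silyl triflate gives a non-participating, base- and Lewis-acid-tolerant protecting group.

**Step 8**
Reactants: 12 5,7,3',4'-tetra-O-benzyl-3-O-(tert-butyldimethylsilyl)-(−)-epicatechin
Product: 13 5,7,3',4'-tetra-O-benzyl-3-O-(tert-butyldimethylsilyl)-4β-methoxy-(−)-epicatechin (3,4-trans)
Conditions: DDQ, MeOH, CH2Cl2, rt
Reagents that add atoms: methanol, CO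
Why: DDQ benzylic oxidation (hydride abstraction at C4 of the electron-rich ring A) gives the C4 cation, which methanol captures anti to the 3-O substituent on the 2,3-cis framework.

**Step 9**
Reactants: 13 5,7,3',4'-tetra-O-benzyl-3-O-(tert-butyldimethylsilyl)-4β-methoxy-(−)-epicatechin
Product: 14 5,7,3',4'-tetra-O-benzyl-3-O-(tert-butyldimethylsilyl)-4β-(4-methylphenylthio)-(−)-epicatechin (3,4-trans)
Conditions: 4-MeC6H4SH, BF3·OEt2, CH2Cl2, −78 → −30 °C
Reagents that add atoms: 4-methylbenzenethiol, Cc1ccc(S)cc1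
Why: Lewis-acid-mediated SN1 exchange (thiolysis) replaces the C4 ether by the soft thioether with β-face attack, giving a group that tolerates hard Lewis acids and is activated only by thiophiles.

**Step 10**
Reactants: 9 3-O-acetyl-5,7,3',4'-tetra-O-benzyl-8-bromo-4β-methoxy-(−)-epicatechin; 14 5,7,3',4'-tetra-O-benzyl-3-O-(tert-butyldimethylsilyl)-4β-(4-methylphenylthio)-(−)-epicatechin
Product: 15 [3-O-acetyl-5,7,3',4'-tetra-O-benzyl-8-bromoepicatechin]-(4β→8)-[5,7,3',4'-tetra-O-benzyl-3-O-(tert-butyldimethylsilyl)-4β-(4-methylphenylthio)epicatechin]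
Conditions: BF3·OEt2, 14 (excess), CH2Cl2, −78 → −30 °C
Reagents that add atoms: none
Why: Friedel–Crafts-type interflavan coupling (SN1) in which the hard Lewis acid ionises the C4–OMe group of 9 but not the C4–S group of 14, the C8 bromine of 9 prevents self-condensation, and C8 of 14 attacks the β face anti to the participating 3-acetoxy group, which sets the 3,4-trans C4 of the top unit.

**Step 11**
Reactants: 16 (+)-epicatechin
Product: 17 5,7,3',4'-tetra-O-benzyl-(+)-epicatechin
Conditions: BnBr, K2CO3, DMF, 0 °C → rt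
Reagents that add atoms: benzyl bromide, BrCc1ccccc1
Why: Williamson etherification of the four phenols, as in step 6.

**Step 12**
Reactants: 17 5,7,3',4'-tetra-O-benzyl-(+)-epicatechin
Product: 18 5,7,3',4'-tetra-O-benzyl-3-O-(tert-butyldimethylsilyl)-(+)-epicatechin
Conditions: TBSOTf, 2,6-lutidine, CH2Cl2, 0 °C
Reagents that add atoms: tert-butyldimethylsilyl triflate, CC(C)(C)[Si](C)(C)OS(=O)(=O)C(F)(F)F
Why: Silylation of the 3-OH gives a non-migrating group that later differentiates O3 from the nucleophilic O4.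

**Step 13**
Reactants: 18 5,7,3',4'-tetra-O-benzyl-3-O-(tert-butyldimethylsilyl)-(+)-epicatechin
Product: 19 5,7,3',4'-tetra-O-benzyl-3-O-(tert-butyldimethylsilyl)-4-hydroxy-(+)-epicatechin (3,4-trans)
Conditions: DDQ, H2O, CH2Cl2/THF, rt
Reagents that add atoms: water, O
Why: DDQ benzylic oxidation with water as the nucleophile gives the flavan-4-ol, whose C4 configuration is irrelevant because it is oxidised next.

**Step 14**
Reactants: 19 5,7,3',4'-tetra-O-benzyl-3-O-(tert-butyldimethylsilyl)-4-hydroxy-(+)-epicatechin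
Product: 20 (2S,3R)-5,7,3',4'-tetra-O-benzyl-3-O-(tert-butyldimethylsilyl)-2,3-cis-flavan-4-one
Conditions: (n-Pr4N)RuO4 (cat.), NMO, 4 Å MS, CH2Cl2, rt
Reagents that add atoms: none
Why: Ley–Griffith oxidation converts the benzylic alcohol into the ketone under neutral conditions that do not epimerise the 2,3-cis α-silyloxy ketone.

**Step 15**
Reactants: 20 (2S,3R)-5,7,3',4'-tetra-O-benzyl-3-O-(tert-butyldimethylsilyl)-2,3-cis-flavan-4-one
Product: 21 5,7,3',4'-tetra-O-benzyl-3-O-(tert-butyldimethylsilyl)-4-hydroxy-(+)-epicatechin (2,3-cis-3,4-cis)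
Conditions: Li[HB(s-Bu)3], THF, −78 °C; then H2O
Reagents that add atoms: none
Why: Carbonyl reduction with a bulky borohydride delivers hydride to the face opposite the axial 3-O-silyl group (1,2-induction in the half-chair), so the new 4-OH is cis to O3 and to the 2-aryl group.

**Step 16**
Reactants: 21 5,7,3',4'-tetra-O-benzyl-3-O-(tert-butyldimethylsilyl)-4-hydroxy-(+)-epicatechin (2,3-cis-3,4-cis)
Product: 22 5,7,3',4'-tetra-O-benzyl-8-bromo-3-O-(tert-butyldimethylsilyl)-4-hydroxy-(+)-epicatechin (2,3-cis-3,4-cis)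
Conditions: NBS (1 equiv), CH2Cl2, −40 °C
Reagents that add atoms: N-bromosuccinimide, O=C1CCC(=O)N1Br
Why: Electrophilic aromatic bromination of benzylated flavan-3-ols is regioselective for C8 and removes the only strongly nucleophilic carbon of this unit, so that only the 4-OH can react in step 17.

**Step 17**
Reactants: 15 top–middle dimer with the 4β-(4-methylphenylthio) group; 22 5,7,3',4'-tetra-O-benzyl-8-bromo-3-O-(tert-butyldimethylsilyl)-4-hydroxy-(+)-epicatechin (2,3-cis-3,4-cis)
Product: 23 protected trimer: [3-O-acetyl-tetra-O-benzyl-8-bromoepicatechin]-(4β→8)-[tetra-O-benzyl-3-O-(tert-butyldimethylsilyl)epicatechin]-(4β→O→4)-[tetra-O-benzyl-8-bromo-3-O-(tert-butyldimethylsilyl)-(2S,3S)-2,3-cis-3,4-cis-flavan-3-ol]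
Conditions: [Me2S–SMe]BF4, 2,6-di-tert-butyl-4-methylpyridine, 4 Å MS, CH2Cl2, −40 → 0 °C
Reagents that add atoms: none
Why: Thiophilic activation (S-methylthiolation) ionises the C4–S bond under buffered non-acidic conditions (SN1 etherification), and the 4-OH of 22 captures the cation on the β face anti to the axial 3-O-silyl group, which sets the 3,4-trans C4 of the middle unit while the 3,4-cis configuration of the bottom unit is carried over unchanged.

**Step 18**
Reactants: 23 protected trimer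
Product: 24 protected trimer with free 3-OH on the top unit
Conditions: K2CO3 (cat.), MeOH/THF, rt
Reagents that add atoms: none
Why: Base-catalysed transesterification (Zemplén-type methanolysis) removes the acetate without touching silyl ethers, aryl bromides or the base-stable bis-benzylic ether.

**Step 19**
Reactants: 24 protected trimer with free 3-OH on the top unit
Product: 25 dodeca-O-benzyl-dibromo trimer with three free 3-OH groups
Conditions: n-Bu4NF, AcOH, THF, rt
Reagents that add atoms: none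
Why: Fluoride-mediated desilylation, buffered with acetic acid, frees both secondary alcohols under conditions that cannot ionise the C4–O–C4 ether.

**Step 20**
Reactants: 25 dodeca-O-benzyl-dibromo trimer with three free 3-OH groups
Product: 26 target, epicatechin-(4β→8)-epicatechin-(4β→O→4)-[(2S,3S)-2,3-cis-3,4-cis-flavan-3,4-diol]
Conditions: H2 (1 atm), Pd(OH)2/C, NaHCO3, THF/MeOH/H2O, rt
Reagents that add atoms: none
Why: Catalytic hydrogenolysis cleaves the unhindered aryl benzyl ethers and the two aryl bromides much faster than the hindered doubly ortho-substituted secondary C4–O–C4 ether, and the hydrogencarbonate buffer neutralises HBr so the ether is not ionised.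

**Compound list**
1 | 3,4-bis(benzyloxy)benzaldehyde | O=Cc1ccc(OCc2ccccc2)c(OCc2ccccc2)c1 | starting material
2 | 4-ethynyl-1,2-bis(benzyloxy)benzene | C#Cc1ccc(OCc2ccccc2)c(OCc2ccccc2)c1 | intermediate
3 | (Z)-2-[3,4-bis(benzyloxy)phenyl]ethenyl acetate | CC(=O)O/C=C\c1ccc(OCc2ccccc2)c(OCc2ccccc2)c1 | intermediate
4 | 2,4,6-trihydroxybenzaldehyde | O=Cc1c(O)cc(O)cc1O | starting material
5 | 2,4-bis(benzyloxy)-6-hydroxybenzaldehyde | O=Cc1c(O)cc(OCc2ccccc2)cc1OCc1ccccc1 | intermediate
6 | 4,6-bis(benzyloxy)-3-bromo-2-hydroxybenzaldehyde | O=Cc1c(O)c(Br)c(OCc2ccccc2)cc1OCc1ccccc1 | intermediate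
7 | 4,6-bis(benzyloxy)-3-bromo-2-hydroxybenzaldehyde dimethyl acetal | COC(OC)c1c(O)c(Br)c(OCc2ccccc2)cc1OCc1ccccc1 | intermediate
8 | (6E)-3,5-bis(benzyloxy)-2-bromo-6-(methoxymethylidene)cyclohexa-2,4-dien-1-one (methoxy ortho-quinone methide) | CO/C=C1\C(OCc2ccccc2)=CC(OCc2ccccc2)=C(Br)C1=O | intermediate
9 | 3-O-acetyl-5,7,3',4'-tetra-O-benzyl-8-bromo-4β-methoxy-(−)-epicatechin, (2R,3R,4S) | c1ccccc1COc1cc(OCc3ccccc3)c2c(c1Br)O[C@H](c1ccc(OCc3ccccc3)c(OCc3ccccc3)c1)[C@H](OC(C)=O)[C@H]2OC | intermediate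
10 | (−)-epicatechin, (2R,3R) | Oc1cc(O)c2c(c1)O[C@H](c1ccc(O)c(O)c1)[C@H](O)C2 | starting material
11 | 5,7,3',4'-tetra-O-benzyl-(−)-epicatechin | c1ccccc1COc1cc(OCc3ccccc3)c2c(c1)O[C@H](c1ccc(OCc3ccccc3)c(OCc3ccccc3)c1)[C@H](O)C2 | intermediate
12 | 5,7,3',4'-tetra-O-benzyl-3-O-(tert-butyldimethylsilyl)-(−)-epicatechin | c1ccccc1COc1cc(OCc3ccccc3)c2c(c1)O[C@H](c1ccc(OCc3ccccc3)c(OCc3ccccc3)c1)[C@H](O[Si](C)(C)C(C)(C)C)C2 | intermediate
13 | 5,7,3',4'-tetra-O-benzyl-3-O-(tert-butyldimethylsilyl)-4β-methoxy-(−)-epicatechin (3,4-trans) | c1ccccc1COc1cc(OCc3ccccc3)c2c(c1)O[C@H](c1ccc(OCc3ccccc3)c(OCc3ccccc3)c1)[C@H](O[Si](C)(C)C(C)(C)C)[C@H]2OC | intermediate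
14 | 5,7,3',4'-tetra-O-benzyl-3-O-(tert-butyldimethylsilyl)-4β-(4-methylphenylthio)-(−)-epicatechin (3,4-trans) | c1ccccc1COc1cc(OCc3ccccc3)c2c(c1)O[C@H](c1ccc(OCc3ccccc3)c(OCc3ccccc3)c1)[C@H](O[Si](C)(C)C(C)(C)C)[C@H]2Sc1ccc(C)cc1 | intermediate
15 | [3-O-acetyl-tetra-O-benzyl-8-bromoepicatechin]-(4β→8)-[tetra-O-benzyl-3-O-(tert-butyldimethylsilyl)-4β-(4-methylphenylthio)epicatechin] | c1ccccc1COc1cc(OCc3ccccc3)c2c(c1Br)O[C@H](c1ccc(OCc3ccccc3)c(OCc3ccccc3)c1)[C@H](OC(C)=O)[C@H]2c1c(OCc3ccccc3)cc(OCc3ccccc3)c2c1O[C@H](c1ccc(OCc3ccccc3)c(OCc3ccccc3)c1)[C@H](O[Si](C)(C)C(C)(C)C)[C@H]2Sc1ccc(C)cc1 | intermediate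
16 | (+)-epicatechin, (2S,3S) | Oc1cc(O)c2c(c1)O[C@@H](c1ccc(O)c(O)c1)[C@@H](O)C2 | starting material
17 | 5,7,3',4'-tetra-O-benzyl-(+)-epicatechin | c1ccccc1COc1cc(OCc3ccccc3)c2c(c1)O[C@@H](c1ccc(OCc3ccccc3)c(OCc3ccccc3)c1)[C@@H](O)C2 | intermediate
18 | 5,7,3',4'-tetra-O-benzyl-3-O-(tert-butyldimethylsilyl)-(+)-epicatechin | c1ccccc1COc1cc(OCc3ccccc3)c2c(c1)O[C@@H](c1ccc(OCc3ccccc3)c(OCc3ccccc3)c1)[C@@H](O[Si](C)(C)C(C)(C)C)C2 | intermediate
19 | 5,7,3',4'-tetra-O-benzyl-3-O-(tert-butyldimethylsilyl)-4-hydroxy-(+)-epicatechin (3,4-trans) | c1ccccc1COc1cc(OCc3ccccc3)c2c(c1)O[C@@H](c1ccc(OCc3ccccc3)c(OCc3ccccc3)c1)[C@@H](O[Si](C)(C)C(C)(C)C)[C@@H]2O | intermediate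
20 | (2S,3R)-5,7,3',4'-tetra-O-benzyl-3-O-(tert-butyldimethylsilyl)-2,3-cis-flavan-4-one | c1ccccc1COc1cc(OCc3ccccc3)c2c(c1)O[C@@H](c1ccc(OCc3ccccc3)c(OCc3ccccc3)c1)[C@@H](O[Si](C)(C)C(C)(C)C)C2=O | intermediate
21 | 5,7,3',4'-tetra-O-benzyl-3-O-(tert-butyldimethylsilyl)-4-hydroxy-(+)-epicatechin (2,3-cis-3,4-cis) | c1ccccc1COc1cc(OCc3ccccc3)c2c(c1)O[C@@H](c1ccc(OCc3ccccc3)c(OCc3ccccc3)c1)[C@@H](O[Si](C)(C)C(C)(C)C)[C@H]2O | intermediate
22 | 5,7,3',4'-tetra-O-benzyl-8-bromo-3-O-(tert-butyldimethylsilyl)-4-hydroxy-(+)-epicatechin (2,3-cis-3,4-cis) | c1ccccc1COc1cc(OCc3ccccc3)c2c(c1Br)O[C@@H](c1ccc(OCc3ccccc3)c(OCc3ccccc3)c1)[C@@H](O[Si](C)(C)C(C)(C)C)[C@H]2O | intermediate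
23 | protected trimer (3-O-acetyl top unit, 3-O-silyl middle and bottom units, twelve benzyl ethers, bromine at C8 of top and bottom units) | c1ccccc1COc1cc(OCc3ccccc3)c2c(c1Br)O[C@H](c1ccc(OCc3ccccc3)c(OCc3ccccc3)c1)[C@H](OC(C)=O)[C@H]2c1c(OCc3ccccc3)cc(OCc3ccccc3)c2c1O[C@H](c1ccc(OCc3ccccc3)c(OCc3ccccc3)c1)[C@H](O[Si](C)(C)C(C)(C)C)[C@H]2O[C@H]1c2c(OCc3ccccc3)cc(OCc3ccccc3)c(Br)c2O[C@@H](c2ccc(OCc3ccccc3)c(OCc3ccccc3)c2)[C@H]1O[Si](C)(C)C(C)(C)C | intermediate
24 | protected trimer with free 3-OH on the top unit | c1ccccc1COc1cc(OCc3ccccc3)c2c(c1Br)O[C@H](c1ccc(OCc3ccccc3)c(OCc3ccccc3)c1)[C@H](O)[C@H]2c1c(OCc3ccccc3)cc(OCc3ccccc3)c2c1O[C@H](c1ccc(OCc3ccccc3)c(OCc3ccccc3)c1)[C@H](O[Si](C)(C)C(C)(C)C)[C@H]2O[C@H]1c2c(OCc3ccccc3)cc(OCc3ccccc3)c(Br)c2O[C@@H](c2ccc(OCc3ccccc3)c(OCc3ccccc3)c2)[C@H]1O[Si](C)(C)C(C)(C)C | intermediate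
25 | dodeca-O-benzyl-dibromo trimer with three free 3-OH groups | c1ccccc1COc1cc(OCc3ccccc3)c2c(c1Br)O[C@H](c1ccc(OCc3ccccc3)c(OCc3ccccc3)c1)[C@H](O)[C@H]2c1c(OCc3ccccc3)cc(OCc3ccccc3)c2c1O[C@H](c1ccc(OCc3ccccc3)c(OCc3ccccc3)c1)[C@H](O)[C@H]2O[C@H]1c2c(OCc3ccccc3)cc(OCc3ccccc3)c(Br)c2O[C@@H](c2ccc(OCc3ccccc3)c(OCc3ccccc3)c2)[C@H]1O | intermediate
26 | target, epicatechin-(4β→8)-epicatechin-(4β→O→4)-[(2S,3S)-2,3-cis-3,4-cis-flavan-3,4-diol] | Oc1cc(O)c2c(c1)O[C@H](c1ccc(O)c(O)c1)[C@H](O)[C@H]2c1c(O)cc(O)c2c1O[C@H](c1ccc(O)c(O)c1)[C@H](O)[C@H]2O[C@H]1c2c(O)cc(O)cc2O[C@@H](c2ccc(O)c(O)c2)[C@H]1O | target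

**Step count and risks**
Total step count: 20. Longest linear sequence: 10 steps (16 → 26 through steps 11–20).

Most likely to fail, first: step 5. The cycloaddition may fail through reversed regiochemistry of the enol ester, loss of the cis alkene geometry in a stepwise cationic pathway, or poor facial selectivity under the chiral acid. The fallback uses known chemistry and gives up the de novo ring construction. It sets out from 11: regioselective bromination with NBS in CH2Cl2 at −40 °C gives 8-bromo-5,7,3',4'-tetra-O-benzyl-(−)-epicatechin F1. Acetylation with Ac2O, pyridine and DMAP gives 3-O-acetyl-8-bromo-5,7,3',4'-tetra-O-benzyl-(−)-epicatechin F2. DDQ oxidation in CH2Cl2/MeOH then installs the 4β-methoxy group and returns to the route at 9.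

Second: step 17. Capture of the hindered C4 cation by the hindered secondary alcohol may be slow, so that proton loss to the flav-3-ene or C-alkylation of a ring A takes over. The fallback changes the order of bond formation so that the ether is made at the monomer stage with the electrophile in excess. From 14 (excess) and 22, the same thiophilic activation gives the middle–bottom ether [tetra-O-benzyl-3-O-(tert-butyldimethylsilyl)epicatechin]-(4β→O→4)-[tetra-O-benzyl-8-bromo-3-O-(tert-butyldimethylsilyl)-(2S,3S)-2,3-cis-3,4-cis-flavan-3-ol] F3. Separately, 9 is converted with 4-methylbenzenethiol and BF3·OEt2 into 3-O-acetyl-5,7,3',4'-tetra-O-benzyl-8-bromo-4β-(4-methylphenylthio)-(−)-epicatechin F4. F4 is then activated with [Me2S–SMe]BF4 and 2,6-di-tert-butyl-4-methylpyridine in the presence of F3, whose most reactive free arene position is C8 of the middle unit. This forms the interflavan bond under neutral conditions that spare the ether and comes back to the route at 23.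

Third: step 20. Hydrogenolytic cleavage of the doubly benzylic C4–O–C4 ether may compete with removal of the benzyl ethers. The fallback changes the order of deprotection so that hydrogenolysis is done while the ether is flanked and shielded by both silyl ethers and the acetate. From 23, H2 with Pd(OH)2/C and NaHCO3 gives the 3-O-acetyl (top) bis(3-O-tert-butyldimethylsilyl) (middle and bottom) derivative of the target F5. K2CO3 in MeOH under argon gives the bis(3-O-tert-butyldimethylsilyl) derivative of the target F6. n-Bu4NF with AcOH in THF then comes back to the route at 26.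

Further compounds
F1 | step 5 | 8-bromo-5,7,3',4'-tetra-O-benzyl-(−)-epicatechin | c1ccccc1COc1cc(OCc3ccccc3)c2c(c1Br)O[C@H](c1ccc(OCc3ccccc3)c(OCc3ccccc3)c1)[C@H](O)C2
F2 | step 5 | 3-O-acetyl-8-bromo-5,7,3',4'-tetra-O-benzyl-(−)-epicatechin | c1ccccc1COc1cc(OCc3ccccc3)c2c(c1Br)O[C@H](c1ccc(OCc3ccccc3)c(OCc3ccccc3)c1)[C@H](OC(C)=O)C2
F3 | step 17 | [tetra-O-benzyl-3-O-(tert-butyldimethylsilyl)epicatechin]-(4β→O→4)-[tetra-O-benzyl-8-bromo-3-O-(tert-butyldimethylsilyl)-(2S,3S)-2,3-cis-3,4-cis-flavan-3-ol] | c1ccccc1COc1cc(OCc3ccccc3)c2c(c1)O[C@H](c1ccc(OCc3ccccc3)c(OCc3ccccc3)c1)[C@H](O[Si](C)(C)C(C)(C)C)[C@H]2O[C@H]1c2c(OCc3ccccc3)cc(OCc3ccccc3)c(Br)c2O[C@@H](c2ccc(OCc3ccccc3)c(OCc3ccccc3)c2)[C@H]1O[Si](C)(C)C(C)(C)C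
F4 | step 17 | 3-O-acetyl-5,7,3',4'-tetra-O-benzyl-8-bromo-4β-(4-methylphenylthio)-(−)-epicatechin | c1ccccc1COc1cc(OCc3ccccc3)c2c(c1Br)O[C@H](c1ccc(OCc3ccccc3)c(OCc3ccccc3)c1)[C@H](OC(C)=O)[C@H]2Sc1ccc(C)cc1
F5 | step 20 | 3-O-acetyl (top) bis(3-O-tert-butyldimethylsilyl) (middle and bottom) derivative of the target | Oc1cc(O)c2c(c1)O[C@H](c1ccc(O)c(O)c1)[C@H](OC(C)=O)[C@H]2c1c(O)cc(O)c2c1O[C@H](c1ccc(O)c(O)c1)[C@H](O[Si](C)(C)C(C)(C)C)[C@H]2O[C@H]1c2c(O)cc(O)cc2O[C@@H](c2ccc(O)c(O)c2)[C@H]1O[Si](C)(C)C(C)(C)C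
F6 | step 20 | bis(3-O-tert-butyldimethylsilyl) (middle and bottom) derivative of the target | Oc1cc(O)c2c(c1)O[C@H](c1ccc(O)c(O)c1)[C@H](O)[C@H]2c1c(O)cc(O)c2c1O[C@H](c1ccc(O)c(O)c1)[C@H](O[Si](C)(C)C(C)(C)C)[C@H]2O[C@H]1c2c(O)cc(O)cc2O[C@@H](c2ccc(O)c(O)c2)[C@H]1O[Si](C)(C)C(C)(C)C
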